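A small charge of precatalyst, 50 µM, works on 10 mM of substrate, so the catalyst forms can hold hardly any of it. The substrate is the limiting reagent in each flask.

the same everywhere: substrate 10 mM; precatalyst 50 µM
- gamma: coupling partner 35 mM; run made earlier
- alpha: coupling partner 200 mM; run made earlier
- maple: coupling partner 62.0 mM; time 2.5 d
- oak: coupling partner 25.0 mM; time 2.5 d
- elm: coupling partner 160 mM; time 2.5 d

| run | time / h | product / % | catalyst intermediate B / % | catalyst intermediate C / % | catalyst intermediate A / % | substrate / % |
|---|---|---|---|---|---|---|
| gamma | 8.00 | 0.9 | 1.8 | 0 | 0.3 | 97.8 |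
| gamma | 15.0 | 2.7 | 0.3 | 1.5 | 0.9 | 97.0 |
| gamma | 20.0 | 4.6 | 0 | 0.9 | 0.8 | 94.7 |
| gamma | 30.0 | 13.6 | 0 | 0.6 | 1.0 | 89.1 |
| gamma | 40.0 | 18.5 | 0.2 | 0.1 | 0 | 79.8 |
| alpha | 3.00 | 1.0 | 1.8 | 1.6 | 0.7 | 98.9 |
| alpha | 8.00 | 11.5 | 0 | 0.8 | 0 | 90.1 |
| alpha | 15.0 | 24.5 | 0.5 | 0 | 1.2 | 76.1 |
| alpha | 25.0 | 44.8 | 0.6 | 0.1 | 0 | 56.9 |
| alpha | 30.0 | 52.3 | 0 | 0 | 0 | 46.6 |
| alpha | 40.0 | 68.4 | 0 | 2.5 | 0.6 | 30.5 |

(scatter of a reading: 1 percentage point)



- which of these there is most of at the end, counted by the substrate in it, maple (catalyst intermediate B / catalyst intermediate C / substrate / catalyst intermediate A / product)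
- which of these there is most of at the end, counted by the substrate in it, oak (catalyst intermediate B / catalyst intermediate C / substrate / catalyst intermediate A / product)
- which of these there is most of at the end, counted by the substrate in it, elm (catalyst intermediate B / catalyst intermediate C / substrate / catalyst intermediate A / product)
- how much there is at the end of the one of these that leads, in percent of the substrate charged: maple
- how much there is at the end of the one of these that leads, in percent of the substrate charged: oak
- how much there is at the end of the one of these that leads, in percent of the substrate charged: elm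

Which leads at the end, substrate or product? The two share nearly all of the charge, so product leads once less than half is left. This reckoning therefore follows the fraction left, through the loss L, the natural logarithm of charged over left. The line between the outcomes is L = 0.693.

How does L depend on the partner? At 40.0 h the gamma run reads 0.226 and the alpha run 1.19. That ratio of 5.27 stands against a ratio of 5.71 in [coupling partner]. So, as a reading at that time and with the other charges the same, L in these two runs stands close to proportional to [coupling partner].

How does L grow with time? In the alpha run it climbs from 0.273 at 15.0 h to 1.19 at 40.0 h, which reads as a power of time with exponent 1.50. Carried on to 2.5 d, that power, as an estimate, multiplies L by 1.84.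

Gamma's L, times that factor, over its partner charge gives the end loss per unit of partner, s = 0.0118 mM⁻¹. Maple gets L = 0.734, barely over the line, with product at 52.0%. Oak gets 0.296, under the line, with substrate at 74.4%. Elm gets 1.89, over it, with product at 84.9%.

The forecast, which saw “an induction period followed by a nearly steady rate”, names product at 51% for maple, substrate at 78% for oak and product at 84% for elm. For oak it keeps more substrate than this reckoning.

The flasks give product at 58.6% in maple, substrate at 76.5% in oak and product at 86.2% in elm. Maple's loss is 0.891, which over its partner charge is 0.0144 mM⁻¹ against s = 0.0118 mM⁻¹, and maple's product stands above both estimates.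

    catalyst intermediate C → free catalyst + product (k = 0.00430 s⁻¹)
    catalyst intermediate B ⇌ by-product + catalyst intermediate C (K = 0.00270 M, k = 0.0920 s⁻¹)
    substrate + free catalyst → catalyst intermediate A (k = 0.920 M⁻¹ s⁻¹)
    coupling partner + catalyst intermediate A → catalyst intermediate B (k = 0.0320 M⁻¹ s⁻¹)
    coupling partner + precatalyst → free catalyst + spent reagent (k = 2.00 × 10⁻⁴ M⁻¹ s⁻¹)

A neighbouring flask is like maple but holds 16 mM of coupling partner, with the same time. The same s gives L = 0.189, under the line, so substrate should lead with 82.8% left. That flask ends with substrate leading and 88% of the substrate left, a loss of 0.132, and its product stands at 12.1%.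

The data are calculated from invented constants; the scatter is artificial.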